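A direct plan would join two ready-made six-membered rings.
It would dearomatise A1, the tertiary allylic ether of 3-methylphloroacetophenone, by an enantioselective palladium-catalysed O-to-C prenyl shift to the chiral monomer A2.
It would then bridge A2 and the prenylated phloroacetophenone A3 with formaldehyde.
The dearomative prenylation that sets the quaternary centre would be weakest: its two faces differ only through distant ring substituents, and the reaction type is untested on acylphloroglucinols.
The selective mono-O-alkylation that prepares A1 would compete with C-alkylation and with reaction at the other two hydroxyls.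
The formaldehyde bridging would give both homodimers beside the mixed dimer, because both partners are nucleophiles of the same kind.

The dearomatised ring (C1 = carbonyl between acetyl-bearing C2 and bridge-bearing C6) is treated as a folded triketide, not as a former arene. Its quaternary C4 sits between the carbonyl carbons C3 and C5, so C3–C4–C5 is an α,α-disubstituted acetoacetate. The ring is disconnected at C1–C2 and C5–C6 into acyclic keto ester 6, whose stereocentre is set by two chelate-controlled alkylations, and dihydrocoumarin 14, which already carries the aromatic ring and the bridge carbon. One operation (Claisen acylation, then Dieckmann closure) builds the trione ring, and the choice of which carbonyl arm becomes C3 or C5 turns the acyclic centre into the ring stereocentre. Dearomatisation, phenol differentiation and bridging of two monomers do not occur.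

Key step: step 6

Remark: lactone 14 is drawn as closed on the hydroxyl para to the acetyl group; the isomer closed on an ortho hydroxyl would be opened in step 6 to the same diketo ester 15.

Step 1
Reactants: 1 methyl (3R)-3-hydroxybutanoate; 2 1-bromo-3-methylbut-2-ene (prenyl bromide)
Product: 3 methyl (2R,3R)-3-hydroxy-2-(3-methylbut-2-en-1-yl)butanoate
Conditions: LiN(iPr)2 (2.2 equiv), THF, −50 °C; 2 (1.3 equiv), DMPU, −50 → −10 °C; aq. NH4Cl
Reagents that add atoms: prenyl bromide (2), CC(C)=CCBr
Why: Fráter–Seebach alkylation, in which the lithium alkoxide–enolate dianion is a rigid six-membered chelate and the bromide attacks C2 on the face anti to the C3 methyl group, which should give the anti (2R,3R) isomer; the C3 centre comes from the starting material.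

Step 2
Reactants: 3 methyl (2R,3R)-3-hydroxy-2-(3-methylbut-2-en-1-yl)butanoate; 4 iodomethane
Product: 5 methyl (2S,3R)-3-hydroxy-2-methyl-2-(3-methylbut-2-en-1-yl)butanoate
Conditions: LiN(iPr)2 (2.3 equiv), THF, −50 → −20 °C; 4 (2.0 equiv), DMPU, −50 → 0 °C; aq. NH4Cl
Reagents that add atoms: iodomethane (4), CI
Why: Second Fráter–Seebach alkylation, in which the chelated dianion of 3 holds the prenyl group in the enolate plane and iodomethane again enters anti to the C3 methyl group, so the order of the two alkylations fixes the quaternary centre as (2S); the small electrophile is kept for the hindered second alkylation.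

Step 3
Reactants: 5 methyl (2S,3R)-3-hydroxy-2-methyl-2-(3-methylbut-2-en-1-yl)butanoate
Product: 6 methyl (2S)-2-methyl-2-(3-methylbut-2-en-1-yl)-3-oxobutanoate
Conditions: Dess–Martin periodinane (1.3 equiv), NaHCO3, CH2Cl2, 0 °C → rt
Reagents that add atoms: none
Why: Dess–Martin oxidation of the hindered secondary alcohol under buffered, non-basic conditions, which erases the C3 centre on purpose, cannot epimerise the quaternary centre and avoids retro-aldol and retro-Claisen cleavage.

Step 4
Reactants: 7 1-(2,4,6-trihydroxyphenyl)ethan-1-one; 2 1-bromo-3-methylbut-2-ene (prenyl bromide)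
Product: 8 1-[2,4,6-trihydroxy-3-(3-methylbut-2-en-1-yl)phenyl]ethan-1-one
Conditions: 2 (1.0 equiv), 10% aq. KOH (1.0 equiv), 0 °C → rt
Reagents that add atoms: prenyl bromide (2), CC(C)=CCBr
Why: Carbon alkylation of the ambident phloroglucinolate in water, where solvation of oxygen favours attack through carbon; the two free ring positions of 7 are equivalent, the degree of alkylation is held by stoichiometry, and no stereocentre is formed.

Step 5
Reactants: 8 1-[2,4,6-trihydroxy-3-(3-methylbut-2-en-1-yl)phenyl]ethan-1-one; 9 formaldehyde; 10 2,2-dimethyl-1,3-dioxane-4,6-dione (Meldrum's acid)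
Product: 14 6-acetyl-5,7-dihydroxy-8-(3-methylbut-2-en-1-yl)-3,4-dihydro-2H-chromen-2-one, via methylidene Meldrum's acid 11 (not isolated), via Michael adduct 12 (not isolated), via lactone acid 13 (not isolated)
Conditions: 10 (1.1 equiv), 37% aq. HCHO (1.1 equiv), L-proline (5 mol%), MeCN, rt, 1 h; then 8 (1.0 equiv), rt; then pyridine, 100 °C
Reagents that add atoms: formaldehyde (9), C=O; Meldrum's acid (10), CC1(C)OC(=O)CC(=O)O1
Why: Yonemitsu-type three-component condensation, in which Knoevenagel condensation gives 11, the only free ring carbon of 8 adds to it as a carbon nucleophile, and on heating the adduct loses acetone, is acylated by the neighbouring hydroxyl and decarboxylates to the dihydrocoumarin; no stereocentre remains.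

Step 6
Reactants: 6 methyl (2S)-2-methyl-2-(3-methylbut-2-en-1-yl)-3-oxobutanoate; 14 6-acetyl-5,7-dihydroxy-8-(3-methylbut-2-en-1-yl)-3,4-dihydro-2H-chromen-2-one
Product: 16 (6R)-4-{[3-acetyl-2,4,6-trihydroxy-5-(3-methylbut-2-en-1-yl)phenyl]methyl}-5-hydroxy-6-methyl-6-(3-methylbut-2-en-1-yl)cyclohex-4-ene-1,3-dione, via diketo ester 15 (not isolated)
Conditions: 6 (1.3 equiv), LiN(iPr)2 (1.35 equiv), THF, −78 °C; add 14 (1.0 equiv) pre-treated with LiN(SiMe3)2 (3.1 equiv) in THF–DMPU, −78 → −30 °C; then LiN(iPr)2 (3.0 equiv), −78 °C → rt; 1 M HCl, 0 °C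
Reagents that add atoms: none
Why: The kinetic lithium enolate of the methyl ketone of 6 (its only enolisable position) attacks the aryl-ester carbonyl of 14 and expels the phenoxide (crossed Claisen acylation, forming C1–C2) to give 15 as its enolate; a second deprotonation at the methylene next to the former lactone carbonyl gives the 1,3-diketone dianion, whose terminal carbanion attacks the non-enolisable methyl ester in a 6-exo-trig Dieckmann closure (forming C5–C6) with loss of methoxide. The closest known reaction types are the acylation of ketone enolates by 3,4-dihydrocoumarins and the base-induced Claisen cyclisation of polyanions of 3,5-dioxoalkanoates to cyclohexane-1,3,5-triones. No stereocentre is formed: the quaternary carbon of 6 becomes C4 unchanged, and because its ketone carbonyl becomes C3 and its ester carbonyl becomes C5, the (S) centre of 6 is the (R) centre of the target. The step needs carbon rather than oxygen cyclisation and reaction at C6 only; the dianion carbanion is the only carbon that reaches the ester through a six-membered transition state (C2 would close a four-membered ring), and the lithium phenoxides switch off the aryl ketone both as an acid and as an electrophile. Amide bases are used throughout because alkoxides would cleave the non-enolisable β-keto ester by retro-Claisen reaction.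

Step 7
Reactants: 16 (6R)-4-{[3-acetyl-2,4,6-trihydroxy-5-(3-methylbut-2-en-1-yl)phenyl]methyl}-5-hydroxy-6-methyl-6-(3-methylbut-2-en-1-yl)cyclohex-4-ene-1,3-dione; 17 acetic anhydride
Product: 19 (4R)-2-acetyl-6-{[3-acetyl-2,4,6-trihydroxy-5-(3-methylbut-2-en-1-yl)phenyl]methyl}-3,5-dihydroxy-4-methyl-4-(3-methylbut-2-en-1-yl)cyclohexa-2,5-dien-1-one, via triacetate 18 (not isolated)
Conditions: 17 (6 equiv), Et3N (8 equiv), 4-(dimethylamino)pyridine (1.0 equiv), CH2Cl2, 0 °C → rt; then K2CO3 (5 equiv), MeOH, rt; 1 M HCl, 0 °C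
Reagents that add atoms: acetic anhydride (17), CC(=O)OC(C)=O
Why: O-acetylation of the phenols and of the trione enol followed by the 4-(dimethylamino)pyridine-mediated O-to-C acyl shift known for 2-acylcyclohexane-1,3-diones, which should end at C2 because only there does an enolised, hydrogen-bonded triketone result (acylation at the substituted C6 is reversible); mild methanolysis then removes the aryl and enol acetates but not the C-acetyl group, and the quaternary centre is untouched.

**Compound list**
1 | methyl (3R)-3-hydroxybutanoate | C[C@@H](O)CC(=O)OC | starting material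
2 | 1-bromo-3-methylbut-2-ene (prenyl bromide) | CC(C)=CCBr | starting material
3 | methyl (2R,3R)-3-hydroxy-2-(3-methylbut-2-en-1-yl)butanoate | C[C@@H](O)[C@@H](CC=C(C)C)C(=O)OC | intermediate
4 | iodomethane | CI | starting material
5 | methyl (2S,3R)-3-hydroxy-2-methyl-2-(3-methylbut-2-en-1-yl)butanoate | C[C@@H](O)[C@](C)(CC=C(C)C)C(=O)OC | intermediate
6 | methyl (2S)-2-methyl-2-(3-methylbut-2-en-1-yl)-3-oxobutanoate | CC(=O)[C@](C)(CC=C(C)C)C(=O)OC | intermediate
7 | 1-(2,4,6-trihydroxyphenyl)ethan-1-one | CC(=O)c1c(O)cc(O)cc1O | starting material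
8 | 1-[2,4,6-trihydroxy-3-(3-methylbut-2-en-1-yl)phenyl]ethan-1-one | CC(=O)c1c(O)cc(O)c(CC=C(C)C)c1O | intermediate
9 | formaldehyde | C=O | starting material
10 | 2,2-dimethyl-1,3-dioxane-4,6-dione (Meldrum's acid) | CC1(C)OC(=O)CC(=O)O1 | starting material
11 | 2,2-dimethyl-5-methylidene-1,3-dioxane-4,6-dione | C=C1C(=O)OC(C)(C)OC1=O | intermediate (not isolated)
12 | 5-{[3-acetyl-2,4,6-trihydroxy-5-(3-methylbut-2-en-1-yl)phenyl]methyl}-2,2-dimethyl-1,3-dioxane-4,6-dione | CC(=O)c1c(O)c(CC=C(C)C)c(O)c(CC2C(=O)OC(C)(C)OC2=O)c1O | intermediate (not isolated)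
13 | 6-acetyl-5,7-dihydroxy-8-(3-methylbut-2-en-1-yl)-2-oxo-3,4-dihydro-2H-chromene-3-carboxylic acid (racemic at C3) | O=C1Oc2c(CC=C(C)C)c(O)c(C(C)=O)c(O)c2CC1C(=O)O | intermediate (not isolated)
14 | 6-acetyl-5,7-dihydroxy-8-(3-methylbut-2-en-1-yl)-3,4-dihydro-2H-chromen-2-one | O=C1CCc2c(O)c(C(C)=O)c(O)c(CC=C(C)C)c2O1 | intermediate
15 | methyl (2S)-7-[3-acetyl-2,4,6-trihydroxy-5-(3-methylbut-2-en-1-yl)phenyl]-2-methyl-2-(3-methylbut-2-en-1-yl)-3,5-dioxoheptanoate | O=C(CC(=O)CCc1c(O)c(CC=C(C)C)c(O)c(C(C)=O)c1O)[C@](C)(CC=C(C)C)C(=O)OC | intermediate (not isolated)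
16 | (6R)-4-{[3-acetyl-2,4,6-trihydroxy-5-(3-methylbut-2-en-1-yl)phenyl]methyl}-5-hydroxy-6-methyl-6-(3-methylbut-2-en-1-yl)cyclohex-4-ene-1,3-dione (enol tautomer drawn; the descriptor refers to it) | O=C1CC(=O)[C@](C)(CC=C(C)C)C(O)=C1Cc2c(O)c(CC=C(C)C)c(O)c(C(C)=O)c2O | intermediate
17 | acetic anhydride | CC(=O)OC(C)=O | starting material
18 | 2-acetyl-4-{[(3R)-5-acetyl-2,4-dihydroxy-3-methyl-3-(3-methylbut-2-en-1-yl)-6-oxocyclohexa-1,4-dien-1-yl]methyl}-6-(3-methylbut-2-en-1-yl)benzene-1,3,5-triyl triacetate | CC(=O)C1=C(O)[C@](C)(CC=C(C)C)C(O)=C(Cc2c(OC(C)=O)c(CC=C(C)C)c(OC(C)=O)c(C(C)=O)c2OC(C)=O)C1=O | intermediate (not isolated)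
19 | (4R)-2-acetyl-6-{[3-acetyl-2,4,6-trihydroxy-5-(3-methylbut-2-en-1-yl)phenyl]methyl}-3,5-dihydroxy-4-methyl-4-(3-methylbut-2-en-1-yl)cyclohexa-2,5-dien-1-one | CC(=O)C1=C(O)[C@](C)(CC=C(C)C)C(O)=C(Cc2c(O)c(CC=C(C)C)c(O)c(C(C)=O)c2O)C1=O | target

Total steps: 7. Longest linear sequence: 5 steps (1 → 3 → 5 → 6 → 16 → 19).

**Steps most likely to fail**

Step 6 (key step). The polyanion may aggregate or precipitate, so that the second deprotonation or the ring closure stalls, or the enolate oxygen may attack the ester and give an enol lactone. The fallback would lower the charge with protecting groups and separate the two bond formations. It sets out from 14: chloromethyl methyl ether and NaH would give 6-acetyl-5,7-bis(methoxymethoxy)-8-(3-methylbut-2-en-1-yl)-3,4-dihydro-2H-chromen-2-one F1. Acylation of the lithium enolate of 6 with F1 and acidic work-up would give the isolated diketo ester methyl (2S)-7-[3-acetyl-6-hydroxy-2,4-bis(methoxymethoxy)-5-(3-methylbut-2-en-1-yl)phenyl]-2-methyl-2-(3-methylbut-2-en-1-yl)-3,5-dioxoheptanoate F2. LiN(iPr)2 (3.2 equiv) would then close F2 to (6R)-4-{[3-acetyl-6-hydroxy-2,4-bis(methoxymethoxy)-5-(3-methylbut-2-en-1-yl)phenyl]methyl}-5-hydroxy-6-methyl-6-(3-methylbut-2-en-1-yl)cyclohex-4-ene-1,3-dione F3. Brief treatment with dilute HCl in methanol at room temperature would remove both acetals and bring the sequence back to 16.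

Step 5. Formaldehyde may bridge two molecules of 8 to a diarylmethane, or Meldrum's acid may add twice to 11, before the mixed adduct forms. The fallback would first fix the one-carbon unit on the arene and then form the carbon–carbon bond by elimination and addition. It sets out from 8: dimethyl(methylidene)ammonium iodide would give the Mannich base 1-{3-[(dimethylamino)methyl]-2,4,6-trihydroxy-5-(3-methylbut-2-en-1-yl)phenyl}ethan-1-one F4. Heating F4 with 10 in pyridine would expel dimethylamine, and the Meldrum's acid anion would trap the resulting ortho-quinone methide to give 12. Loss of acetone and carbon dioxide through 13 would bring the sequence back to 14.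

Step 7. The acetyl group may stay on oxygen, may enter at C6, or may be lost again during the methanolysis. The fallback would functionalise C2 by condensation instead of acylation. It sets out from 16: N,N-dimethylacetamide dimethyl acetal would condense with the C2 methylene at room temperature to give the enaminone (4R)-6-{[3-acetyl-2,4,6-trihydroxy-5-(3-methylbut-2-en-1-yl)phenyl]methyl}-2-[1-(dimethylamino)ethylidene]-5-hydroxy-4-methyl-4-(3-methylbut-2-en-1-yl)cyclohex-5-ene-1,3-dione F5. Mild aqueous hydrolysis (dilute NaOH, then acidification) would release dimethylamine and come back to the route at 19.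

**Further compounds**
F1 | step 6 | 6-acetyl-5,7-bis(methoxymethoxy)-8-(3-methylbut-2-en-1-yl)-3,4-dihydro-2H-chromen-2-one | O=C1CCc2c(OCOC)c(C(C)=O)c(OCOC)c(CC=C(C)C)c2O1
F2 | step 6 | methyl (2S)-7-[3-acetyl-6-hydroxy-2,4-bis(methoxymethoxy)-5-(3-methylbut-2-en-1-yl)phenyl]-2-methyl-2-(3-methylbut-2-en-1-yl)-3,5-dioxoheptanoate | O=C(CC(=O)CCc1c(O)c(CC=C(C)C)c(OCOC)c(C(C)=O)c1OCOC)[C@](C)(CC=C(C)C)C(=O)OC
F3 | step 6 | (6R)-4-{[3-acetyl-6-hydroxy-2,4-bis(methoxymethoxy)-5-(3-methylbut-2-en-1-yl)phenyl]methyl}-5-hydroxy-6-methyl-6-(3-methylbut-2-en-1-yl)cyclohex-4-ene-1,3-dione | O=C1CC(=O)[C@](C)(CC=C(C)C)C(O)=C1Cc2c(O)c(CC=C(C)C)c(OCOC)c(C(C)=O)c2OCOC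
F4 | step 5 | 1-{3-[(dimethylamino)methyl]-2,4,6-trihydroxy-5-(3-methylbut-2-en-1-yl)phenyl}ethan-1-one | CC(=O)c1c(O)c(CN(C)C)c(O)c(CC=C(C)C)c1O
F5 | step 7 | (4R)-6-{[3-acetyl-2,4,6-trihydroxy-5-(3-methylbut-2-en-1-yl)phenyl]methyl}-2-[1-(dimethylamino)ethylidene]-5-hydroxy-4-methyl-4-(3-methylbut-2-en-1-yl)cyclohex-5-ene-1,3-dione | CN(C)C(C)=C1C(=O)[C@](C)(CC=C(C)C)C(O)=C(Cc2c(O)c(CC=C(C)C)c(O)c(C(C)=O)c2O)C1=O
A1 | direct plan | 1-{2,6-dihydroxy-3-methyl-4-[(2-methylbut-3-en-2-yl)oxy]phenyl}ethan-1-one | CC(=O)c1c(O)cc(OC(C)(C)C=C)c(C)c1O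
A2 | direct plan | (4R)-2-acetyl-3,5-dihydroxy-4-methyl-4-(3-methylbut-2-en-1-yl)cyclohexa-2,5-dien-1-one | CC(=O)C1=C(O)[C@](C)(CC=C(C)C)C(O)=CC1=O
A3 | direct plan | 1-[2,4,6-trihydroxy-3-(3-methylbut-2-en-1-yl)phenyl]ethan-1-one | CC(=O)c1c(O)cc(O)c(CC=C(C)C)c1O
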